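Everything rests on cutting ring A (the acetyl-bearing filicinic ring) at its C5 carbonyl carbon. This carbon lies para to the quaternary C2(CH3)2 and between the bridge-bearing C4 and the acetyl-bearing C6. The other five ring carbons, C4–C3(=O)–C2Me2–C1(=O)–C6, are the chain of 3,3-dimethylpentane-2,4-dione. In one operation dimethyl carbonate acylates both α-carbons of such a diketone, forming C4–C5 and C5–C6 and closing ring A. The precursor is an acyclic gem-dimethyl 1,3-diketone whose longer arm already ends in the central ring B. Ring B is masked as its tris(benzyl ether) so that the phenols are later freed by neutral hydrogenolysis. Ring C arrives last by Mannich-type methylene transfer.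

Key step: step 4

Remark on the chemistry: the β-triketone rings are written in one enol form throughout. Their tautomers interconvert freely, and the target (filixic acid ABP, C33H38O12) has no stereocentre.

Step 1
Reactants: 1 2,4,6-trihydroxybenzaldehyde
Product: 2 2,4,6-tris(benzyloxy)benzaldehyde
Conditions: BnBr (3.5 equiv), K2CO3 (4 equiv), DMF, rt → 50 °C
Reagents that add atoms: benzyl bromide, BrCc1ccccc1
Why: Williamson ether synthesis: the three phenoxides are O-alkylated by a reactive benzylic bromide, and the electron-withdrawing formyl group tempers the carbon nucleophilicity of the ring so that C-benzylation should stay minor.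

Step 2
Reactants: 3 3,3-dimethylpentane-2,4-dione; 2 2,4,6-tris(benzyloxy)benzaldehyde
Product: 5 (E)-3,3-dimethyl-6-[2,4,6-tris(benzyloxy)phenyl]hex-5-ene-2,4-dione, via aldol adduct 4 (not isolated)
Conditions: LiN(i-Pr)2 (LDA, 1.15 equiv), 3 (1.2 equiv), THF, −78 °C; 2 (1.0 equiv), −78 °C; AcOH quench at −78 °C; crude 4, p-TsOH·H2O (5 mol %), toluene, rt
Reagents that add atoms: none
Why: Directed aldol addition of a kinetic lithium enolate followed by acid-catalysed E1 dehydration (an aldol condensation in two stages): the non-nucleophilic base and the cold acidic quench spare the cleavage-prone 2,2-disubstituted 1,3-diketone from retro-Claisen attack and from acetyl transfer to the aldolate oxygen, one equivalent of base keeps the reaction on one methyl group, and the carbinol of racemic 4 ionises so easily next to the trialkoxyaryl ring that a trace of acid should deliver the conjugated E-alkene, erasing the transient stereocentre.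

Step 3
Reactants: 5 (E)-3,3-dimethyl-6-[2,4,6-tris(benzyloxy)phenyl]hex-5-ene-2,4-dione
Product: 6 3,3-dimethyl-6-[2,4,6-tris(benzyloxy)phenyl]hexane-2,4-dione
Conditions: H2 (1 atm), Pd/C (10 wt % Pd), 2,2'-bipyridyl (0.5 equiv), MeOH–THF, rt
Reagents that add atoms: none
Why: Chemoselective catalytic hydrogenation: Pd/C poisoned by a nitrogen base still saturates a conjugated C=C bond but no longer hydrogenolyses aryl benzyl ethers, and the two ketones are inert at 1 atm.

Step 4
Reactants: 6 3,3-dimethyl-6-[2,4,6-tris(benzyloxy)phenyl]hexane-2,4-dione; 7 dimethyl carbonate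
Product: 9 2,2-dimethyl-4-[2,4,6-tris(benzyloxy)benzyl]cyclohexane-1,3,5-trione (enol form), via keto ester 8 (not isolated)
Conditions: KN(SiMe3)2 (3.2 equiv), THF (0.03 M), −78 → 0 °C; 7 (1.05 equiv) added over 1 h at 0 °C; then 50 °C; cold 1 M HCl; argon throughout
Reagents that add atoms: dimethyl carbonate (7), COC(=O)OC
Why: Full pre-enolisation with a hindered amide base turns 6 into its potassium enolates before any methoxide exists, and a carbonyl that is already an enolate cannot depart as a second carbanion, which shuts down retro-Claisen cleavage at the quaternary carbon. The less hindered CH2=C(O−) terminus attacks dimethyl carbonate (crossed Claisen carboxylation of a ketone) to give keto ester 8, and the enolate on the far side of CMe2 then adds to that ester and expels methoxide (Dieckmann condensation); the opposite order of the two acylations ends in the same ring. The six-membered ring closes in a 6-(enolendo)-exo-trig mode and is helped by the gem-dimethyl effect. No stereocentre results, because C4 ends up in an enol or enolate. The selectivity needed is C- over O-cyclisation and single over double carboxylation: an enol lactone or enol carbonate is itself an acyl donor that methoxide reopens, so all species should drain to the doubly deprotonated trione, while slow addition of one equivalent of 7 at high dilution limits a second carboxylation and intermolecular Claisen reaction. The closest known reactions are the carbonate carboxylation of ketone enolates, the (5+1) closure of 2-hydroxyacetophenones with dialkyl carbonates to 4-hydroxycoumarins, and the Dieckmann closure of 3,5-dioxo esters to cyclohexane-1,3,5-triones.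

Step 5
Reactants: 9 2,2-dimethyl-4-[2,4,6-tris(benzyloxy)benzyl]cyclohexane-1,3,5-trione
Product: 11 6-acetyl-2,2-dimethyl-4-[2,4,6-tris(benzyloxy)benzyl]cyclohexane-1,3,5-trione (enol form), via enol acetate 10 (not isolated)
Conditions: AcCl (1.1 equiv), Et3N (2.5 equiv), CH2Cl2, 0 °C; then DMAP (0.3 equiv), rt; 1 M HCl wash
Reagents that add atoms: acetyl chloride, CC(=O)Cl
Why: O-acylation followed by DMAP-catalysed O-to-C acyl migration, the standard entry to 2-acylcyclohexane-1,3-diones: only acylation at the unsubstituted C6 gives an enolisable tricarbonyl that Et3N deprotonates, so this isomer is the thermodynamic sink, and the benzyl-protected arene is inert under basic conditions.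

Step 6
Reactants: 11 6-acetyl-2,2-dimethyl-4-[2,4,6-tris(benzyloxy)benzyl]cyclohexane-1,3,5-trione
Product: 12 6-acetyl-4-[3-butanoyl-2,4,6-tris(benzyloxy)benzyl]-2,2-dimethylcyclohexane-1,3,5-trione (enol form)
Conditions: n-PrCO2H (2.2 equiv) and (CF3CO)2O (2.0 equiv) premixed, CH2Cl2, 0 °C; then 11, 0 °C → rt; aq NaHCO3–MeOH work-up
Reagents that add atoms: butanoic acid, CCCC(=O)O
Why: Friedel–Crafts acylation with a mixed carboxylic–trifluoroacetic anhydride, which acylates 1,3,5-trialkoxybenzenes without a metal Lewis acid: the two free positions of ring B are equivalent, ring A has no free carbon left, the benzyl ethers block xanthene-type cyclodehydration, premixing with excess butanoic acid leaves no free (CF3CO)2O for trifluoroacetylation, and any enol esters are cleaved in the work-up.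

Step 7
Reactants: 12 6-acetyl-4-[3-butanoyl-2,4,6-tris(benzyloxy)benzyl]-2,2-dimethylcyclohexane-1,3,5-trione
Product: 13 6-acetyl-4-(3-butanoyl-2,4,6-trihydroxybenzyl)-2,2-dimethylcyclohexane-1,3,5-trione (enol form; norflavaspidic acid AB)
Conditions: H2 (1 atm), Pd/C (10 wt % Pd), EtOAc–MeOH, rt
Reagents that add atoms: none
Why: Catalytic hydrogenolysis of aryl benzyl ethers, a neutral unmasking chosen because the ring A–CH2–ring B bond joins a very stabilised benzylic cation to a very good carbon leaving group and would be endangered by the boron or aluminium halides that methyl ethers demand; the chelated aryl ketone and the enolised triketone are not reduced under these conditions.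

Step 8
Reactants: 14 1-(2,4,6-trihydroxyphenyl)propan-1-one (flopropione)
Product: 15 2,2-dimethyl-4-propanoylcyclohexane-1,3,5-trione (enol form; propionylfilicinic acid)
Conditions: NaOMe (3 equiv), MeI (2.2 equiv), MeOH, 0 °C → rt; 1 M HCl
Reagents that add atoms: iodomethane, CI
Why: Dearomatising geminal C-methylation of an acylphloroglucinol anion, the known entry to acylfilicinic acids: the second methyl group enters at the already methylated carbon, the ring can no longer rearomatise, and the strongly acidic triketone anion that results is a weaker nucleophile, which limits further methylation on this cheap side branch.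

Step 9
Reactants: 15 propionylfilicinic acid; 16 N,N-dimethylmethyleneiminium iodide (Eschenmoser's salt); 13 norflavaspidic acid AB
Product: 19 filixic acid ABP (target), via Mannich base 17 (not isolated), via methylidene trione 18 (not isolated)
Conditions: 15 (1.1 equiv), Et3N (1.1 equiv), 16 (1.1 equiv), MeCN, 0 °C → rt; then 13 (1.0 equiv), 40 °C; 1 M HCl wash
Reagents that add atoms: N,N-dimethylmethyleneiminium iodide (16), C[N+](C)=C.[I-]
Why: Mannich aminomethylation of the only free ring carbon of 15, retro-Michael loss of dimethylamine to methide 18, and Michael-type C-alkylation by the last free carbon of ring B, the known Mannich-base route to unsymmetrical methylene-bridged acylphloroglucinols: complete conversion of 15 before 13 is added and a medium buffered by the acidic triketones, with no hydroxide or alkoxide, should suppress homodimer formation and exchange of the bridge already present.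

Compound list
1 | 2,4,6-trihydroxybenzaldehyde | O=Cc1c(O)cc(O)cc1O | starting material
2 | 2,4,6-tris(benzyloxy)benzaldehyde | O=Cc1c(OCc2ccccc2)cc(OCc2ccccc2)cc1OCc1ccccc1 | intermediate
3 | 3,3-dimethylpentane-2,4-dione | CC(=O)C(C)(C)C(C)=O | starting material
4 | 6-hydroxy-3,3-dimethyl-6-[2,4,6-tris(benzyloxy)phenyl]hexane-2,4-dione (racemic, not isolated) | CC(=O)C(C)(C)C(=O)CC(O)c1c(OCc2ccccc2)cc(OCc2ccccc2)cc1OCc1ccccc1 | intermediate
5 | (E)-3,3-dimethyl-6-[2,4,6-tris(benzyloxy)phenyl]hex-5-ene-2,4-dione | CC(=O)C(C)(C)C(=O)/C=C/c1c(OCc2ccccc2)cc(OCc2ccccc2)cc1OCc1ccccc1 | intermediate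
6 | 3,3-dimethyl-6-[2,4,6-tris(benzyloxy)phenyl]hexane-2,4-dione | CC(=O)C(C)(C)C(=O)CCc1c(OCc2ccccc2)cc(OCc2ccccc2)cc1OCc1ccccc1 | intermediate
7 | dimethyl carbonate | COC(=O)OC | starting material
8 | methyl 4,4-dimethyl-3,5-dioxo-7-[2,4,6-tris(benzyloxy)phenyl]heptanoate (not isolated) | COC(=O)CC(=O)C(C)(C)C(=O)CCc1c(OCc2ccccc2)cc(OCc2ccccc2)cc1OCc1ccccc1 | intermediate
9 | 2,2-dimethyl-4-[2,4,6-tris(benzyloxy)benzyl]cyclohexane-1,3,5-trione (enol form) | O=C1C=C(O)C(C)(C)C(O)=C1Cc1c(OCc2ccccc2)cc(OCc2ccccc2)cc1OCc1ccccc1 | intermediate
10 | enol acetate of 9 (one O-regioisomer drawn, not isolated) | CC(=O)OC1=CC(=O)C(C)(C)C(O)=C1Cc1c(OCc2ccccc2)cc(OCc2ccccc2)cc1OCc1ccccc1 | intermediate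
11 | 6-acetyl-2,2-dimethyl-4-[2,4,6-tris(benzyloxy)benzyl]cyclohexane-1,3,5-trione (enol form) | CC(=O)C1=C(O)C(C)(C)C(O)=C(Cc2c(OCc3ccccc3)cc(OCc3ccccc3)cc2OCc2ccccc2)C1=O | intermediate
12 | 6-acetyl-4-[3-butanoyl-2,4,6-tris(benzyloxy)benzyl]-2,2-dimethylcyclohexane-1,3,5-trione (enol form) | CCCC(=O)c1c(OCc2ccccc2)cc(OCc2ccccc2)c(CC2=C(O)C(C)(C)C(O)=C(C(C)=O)C2=O)c1OCc1ccccc1 | intermediate
13 | 6-acetyl-4-(3-butanoyl-2,4,6-trihydroxybenzyl)-2,2-dimethylcyclohexane-1,3,5-trione (enol form; norflavaspidic acid AB) | CCCC(=O)c1c(O)cc(O)c(CC2=C(O)C(C)(C)C(O)=C(C(C)=O)C2=O)c1O | intermediate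
14 | 1-(2,4,6-trihydroxyphenyl)propan-1-one (flopropione) | CCC(=O)c1c(O)cc(O)cc1O | starting material
15 | 2,2-dimethyl-4-propanoylcyclohexane-1,3,5-trione (enol form; propionylfilicinic acid) | CCC(=O)C1=C(O)C(C)(C)C(O)=CC1=O | intermediate
16 | N,N-dimethylmethyleneiminium iodide (Eschenmoser's salt) | C[N+](C)=C.[I-] | starting material
17 | 4-[(dimethylamino)methyl]-2,2-dimethyl-6-propanoylcyclohexane-1,3,5-trione (enol form, not isolated) | CCC(=O)C1=C(O)C(C)(C)C(O)=C(CN(C)C)C1=O | intermediate
18 | 2,2-dimethyl-4-methylidene-6-propanoylcyclohexane-1,3,5-trione (enol form, not isolated) | CCC(=O)C1=C(O)C(C)(C)C(=O)C(=C)C1=O | intermediate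
19 | filixic acid ABP: butanoylphloroglucinol ring B joined through CH2 bridges to acetylfilicinic ring A and propionylfilicinic ring C | CCCC(=O)c1c(O)c(CC2=C(O)C(C)(C)C(O)=C(C(C)=O)C2=O)c(O)c(CC2=C(O)C(C)(C)C(O)=C(C(=O)CC)C2=O)c1O | target

Total step count: 9. Longest linear sequence: 8 (steps 1–7 and 9); step 8 is a one-step side branch.

Steps most likely to fail

1. Step 4. Three things may go wrong.
- Incomplete enolisation would let the released methoxide cleave the diketone at the quaternary carbon.
- The sequence may stall at the open keto ester, whose own enolate deactivates the ester toward ring closure.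
- A second carboxylation or an intermolecular Claisen reaction may compete.

Fallback: ring A is taken from a dearomatised arene instead of being closed from a chain. It sets out from aldehyde 2 and comes back at 11.
- Commercial 1-(2,4,6-trihydroxyphenyl)ethanone is gem-dimethylated with MeI and NaOMe in MeOH, as in step 8, to acetylfilicinic acid F1.
- F1 and 2 are stirred with catalytic L-proline and diethyl 2,6-dimethyl-1,4-dihydropyridine-3,5-dicarboxylate (Hantzsch ester) in CH2Cl2–EtOH at rt.
- Knoevenagel condensation gives the arylidene trione F2, whose alkene geometry is immaterial.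
- F2 is reduced in the same flask by conjugate hydride transfer to 11.

2. Step 9. Three things may go wrong.
- Retro-Michael cleavage and re-addition may exchange the methylene bridges and scramble the three rings.
- The methide may be consumed by self-condensation or by unreacted filicinic partner.
- Reversible O-alkylation may slow the C–C bond formation.

Fallback: the roles of the partners are reversed. It sets out from 13 and comes back at 19.
- 13 is aminomethylated at its last aromatic carbon with 16 and Et3N in MeCN, and the ring B Mannich base F3 is isolated.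
- F3 is then warmed with 15 in dioxane at about 60 °C.
- Loss of dimethylamine generates the ortho-quinone methide of ring B, which is trapped by the free ring carbon of 15 to give 19.

3. Step 6. Three things may go wrong.
- The liberated trifluoroacetic acid may heterolyse the ring A–CH2–ring B bond.
- It may cause loss or migration of benzyl groups.
- Ring B may be acylated twice.

Fallback: unmasking comes first and a nitrilium electrophile replaces the acylium donor. It sets out from 11 and comes back at 13.
- 11 is hydrogenolysed (H2, Pd/C, EtOAc–MeOH) to the free triol F4.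
- F4 undergoes a Houben–Hoesch reaction with butanenitrile, ZnCl2 and HCl gas in Et2O at 0 °C, precipitating the ketiminium chloride F5. This salt cannot react a second time.
- Warm water hydrolyses F5 to 13.

Further compounds
F1 | step 4 | 4-acetyl-2,2-dimethylcyclohexane-1,3,5-trione (enol form; acetylfilicinic acid) | CC(=O)C1=C(O)C(C)(C)C(O)=CC1=O
F2 | step 4 | 6-acetyl-2,2-dimethyl-4-[2,4,6-tris(benzyloxy)benzylidene]cyclohexane-1,3,5-trione (enol form) | CC(=O)C1=C(O)C(C)(C)C(=O)/C(=C/c2c(OCc3ccccc3)cc(OCc3ccccc3)cc2OCc2ccccc2)C1=O
F3 | step 9 | 6-acetyl-4-{3-butanoyl-5-[(dimethylamino)methyl]-2,4,6-trihydroxybenzyl}-2,2-dimethylcyclohexane-1,3,5-trione (enol form) | CCCC(=O)c1c(O)c(CN(C)C)c(O)c(CC2=C(O)C(C)(C)C(O)=C(C(C)=O)C2=O)c1O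
F4 | step 6 | 6-acetyl-2,2-dimethyl-4-(2,4,6-trihydroxybenzyl)cyclohexane-1,3,5-trione (enol form) | CC(=O)C1=C(O)C(C)(C)C(O)=C(Cc2c(O)cc(O)cc2O)C1=O
F5 | step 6 | ketiminium chloride of 13 (C=NH2+ in place of the butanoyl C=O) | CCCC(=[NH2+])c1c(O)cc(O)c(CC2=C(O)C(C)(C)C(O)=C(C(C)=O)C2=O)c1O.[Cl-]
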